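## Retrosynthetic overview

1. Last bond: the C6–O acyl bond, formed by a new protecting-group-free vanilloyl transfer from vanillic acid to the dauc-2-ene-4β,6α,8β-triol.
2. C8–O bond: Markovnikov radical hydration of a trisubstituted C7=C8 alkene; the C4 carbinol comes from isopropyl addition to a cyclopentenone carbonyl.
3. Seven-membered ring: ring-closing metathesis (C7=C8) of a vinyl carbinol with a 1,1-disubstituted alkene; C5–C6 by an anti aldol with acrolein.
4. C1 quaternary centre: copper-catalysed asymmetric conjugate addition to 3-methylcyclopent-2-en-1-one, then dehydrogenation to the enone.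
5. Ring order: the five-membered ring comes from the starting material; the seven-membered ring is closed second.

Assumption: daucane numbering is used for the core (C1 quaternary methyl carbon, C2=C3, C4 isopropyl carbinol, C5 ring-fusion CH, C6 ester carbon, C8 methyl carbinol), β is the face of the C1 methyl, and the target SMILES is read as 1β-CH3, 4β-OH, 5α-H, 6α-acyloxy, 8β-OH, i.e. (3S,3aS,4S,6R,8aS) in azulene numbering.

## Route

Step 1
Reactants: 1 3-methylcyclopent-2-en-1-one; 2 4-bromo-2-methylbut-1-ene
Product: 4 (S)-3-methyl-3-(3-methylbut-3-en-1-yl)cyclopentan-1-one, via (3-methylbut-3-en-1-yl)magnesium bromide 3 (not isolated)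
Conditions: 2, Mg, Et2O, 35 °C; then 1, Cu(OTf)2 (3 mol %), chiral C2-symmetric imidazolinium chloride (4 mol %), Et2O, −30 → 0 °C; dilute aq. HCl
Reagents that add atoms: none
Why: Copper-catalysed asymmetric conjugate addition of a Grignard reagent to a β-methyl cyclic enone (Alexakis-type NHC–copper catalysis) builds the C1 quaternary stereocentre, the imidazolinium enantiomer being chosen so that the butenyl group is delivered to the face giving (S)-4, and the remote 1,1-disubstituted alkene is inert.

Step 2
Reactants: 4 (S)-3-methyl-3-(3-methylbut-3-en-1-yl)cyclopentan-1-one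
Product: 5 (R)-4-methyl-4-(3-methylbut-3-en-1-yl)cyclopent-2-en-1-one
Conditions: 2-iodoxybenzoic acid (IBX, 2.2 equiv), 4-methoxypyridine N-oxide (2.2 equiv), DMSO, 25 °C
Reagents that add atoms: none
Why: IBX-mediated α,β-dehydrogenation of the ketone (Nicolaou) can take place only towards C2–C3, because the other α-carbon adjoins the quaternary centre and has no β-hydrogen, so a single enone forms and the stereocentre is untouched (its descriptor becomes R only through the priority rules).

Step 3
Reactants: 5 (R)-4-methyl-4-(3-methylbut-3-en-1-yl)cyclopent-2-en-1-one; 6 acrolein (prop-2-enal)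
Product: 7 (4S,5S)-5-[(1S)-1-hydroxyprop-2-en-1-yl]-4-methyl-4-(3-methylbut-3-en-1-yl)cyclopent-2-en-1-one
Conditions: LiN(iPr)2, THF, −78 °C; 6, −78 °C, 10 min; AcOH
Reagents that add atoms: none
Why: Directed aldol addition (Zimmerman–Traxler) of the kinetic cross-conjugated lithium enolate, which can form only at C5: acrolein adds 1,2 on the enolate face cis to the C1 methyl and anti to the larger butenyl chain (sets C5) and the cyclic E-enolate chair gives the anti aldol (sets C6 as the later 6α-carbinol), the minor diastereomers being removed by chromatography.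

Step 4
Reactants: 7 (4S,5S)-5-[(1S)-1-hydroxyprop-2-en-1-yl]-4-methyl-4-(3-methylbut-3-en-1-yl)cyclopent-2-en-1-one
Product: 8 (3aS,4S,8aS)-4-hydroxy-6,8a-dimethyl-3a,4,7,8-tetrahydroazulen-3(8aH)-one
Conditions: second-generation Grubbs catalyst (5 mol %), CH2Cl2 (0.005 mol/L), 40 °C
Reagents that add atoms: none
Why: Ring-closing metathesis between the vinyl carbinol and the 1,1-disubstituted alkene closes the seven-membered ring as the trisubstituted C7=C8 alkene with loss of ethene, the electron-poor endocyclic enone alkene does not take part, and the trans ring fusion set in step 3 is carried through unchanged.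

Step 5
Reactants: 8 (3aS,4S,8aS)-4-hydroxy-6,8a-dimethyl-3a,4,7,8-tetrahydroazulen-3(8aH)-one; 9 isopropylmagnesium chloride
Product: 10 (3S,3aS,4S,8aS)-6,8a-dimethyl-3-(propan-2-yl)-3,3a,4,7,8,8a-hexahydroazulene-3,4-diol
Conditions: LaCl3·2LiCl (1.1 equiv), THF, 0 °C; 9 (3 equiv), −78 → −20 °C; H2O
Reagents that add atoms: none
Why: Lanthanum-promoted 1,2-addition of a Grignard reagent to an enolisable enone (Knochel conditions): the first equivalent only deprotonates the C6 hydroxyl, and the isopropyl group then attacks the C4 carbonyl from the α face, anti to the C5–C6 bond on the neighbouring carbon and to the β methyl at C1, which gives the 4β tertiary allylic alcohol.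

Step 6
Reactants: 10 (3S,3aS,4S,8aS)-6,8a-dimethyl-3-(propan-2-yl)-3,3a,4,7,8,8a-hexahydroazulene-3,4-diol
Product: 11 (3S,3aS,4S,6R,8aS)-6,8a-dimethyl-3-(propan-2-yl)-3,3a,4,5,6,7,8,8a-octahydroazulene-3,4,6-triol
Conditions: Co(acac)2 (20 mol %), PhSiH3 (2.5 equiv), O2 (1 atm), THF, 23 °C
Reagents that add atoms: dioxygen (O=O)
Why: Mukaiyama hydration (cobalt-hydride hydrogen-atom transfer): the hydrogen atom adds to C7 of the trisubstituted alkene far faster than to the cis-disubstituted C2=C3 alkene, the tertiary C8 radical is trapped by O2 preferentially along the axial β trajectory that leaves the C8 methyl equatorial (about 3–4:1 expected, 8-epimer removed by chromatography), and the peroxide is reduced in the same pot to the 8β tertiary alcohol.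

Step 7
Reactants: 11 (3S,3aS,4S,6R,8aS)-6,8a-dimethyl-3-(propan-2-yl)-3,3a,4,5,6,7,8,8a-octahydroazulene-3,4,6-triol; 12 vanillic acid (4-hydroxy-3-methoxybenzoic acid)
Product: 15 (3S,3aS,4S,6R,8aS)-3,6-dihydroxy-6,8a-dimethyl-3-(propan-2-yl)-3,3a,4,5,6,7,8,8a-octahydroazulen-4-yl 4-hydroxy-3-methoxybenzoate, via vanillic acid O-acylisourea 13 (not isolated), via 2-methoxy-4-(oxomethylidene)cyclohexa-2,5-dien-1-one 14 (not isolated)
Conditions: 12 (2.5 equiv), N,N'-diisopropylcarbodiimide (2.5 equiv), MeCN–THF, 0 °C; then 11, DBU (3 equiv, slow addition), 4 Å MS, 0 → 40 °C; then MeOH, K2CO3 (cat.), 0 °C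
Reagents that add atoms: none
Why: Proposed new method: base-triggered para-oxoketene acyl transfer, in which the carbodiimide turns unprotected vanillic acid into O-acylisourea 13, its phenoxide (DBU) expels the isourea by 1,6-elimination (E1cB) to give quinoid ketene 14, and 14 is captured at the acyl carbon by the only non-tertiary hydroxyl (C6–OH) with rearomatisation; capture by phenoxides only gives aryl vanillates that re-enter the E1cB manifold or are cleaved in the methanol quench, whereas the alkyl ester (alkoxide leaving group) is E1cB-inert and acts as the sink, so no phenol protection is needed and no stereocentre is touched (C6 retained); the closest known chemistry is the dissociative E1cB acyl transfer of aryl 4-hydroxybenzoates through para-oxoketenes, ortho-quinone-ketene salicylate formation from benzodioxinones and the Steglich esterification.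

## Compound list

1 | 3-methylcyclopent-2-en-1-one | CC1=CC(=O)CC1 | starting material
2 | 4-bromo-2-methylbut-1-ene | C=C(C)CCBr | starting material
3 | (3-methylbut-3-en-1-yl)magnesium bromide | C=C(C)CC[Mg]Br | intermediate
4 | (S)-3-methyl-3-(3-methylbut-3-en-1-yl)cyclopentan-1-one | O=C1CC[C@](C)(CCC(C)=C)C1 | intermediate
5 | (R)-4-methyl-4-(3-methylbut-3-en-1-yl)cyclopent-2-en-1-one | O=C1C=C[C@](C)(CCC(C)=C)C1 | intermediate
6 | acrolein (prop-2-enal) | C=CC=O | starting material
7 | (4S,5S)-5-[(1S)-1-hydroxyprop-2-en-1-yl]-4-methyl-4-(3-methylbut-3-en-1-yl)cyclopent-2-en-1-one (hydroxyallyl group cis to the ring methyl, anti aldol) | O[C@@H](C=C)[C@H]1C(=O)C=C[C@]1(C)CCC(C)=C | intermediate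
8 | (3aS,4S,8aS)-4-hydroxy-6,8a-dimethyl-3a,4,7,8-tetrahydroazulen-3(8aH)-one (trans-fused; 1β-CH3, 5α-H, 6α-OH in daucane numbering) | O[C@H]1C=C(C)CC[C@@]2(C)C=CC(=O)[C@H]12 | intermediate
9 | isopropylmagnesium chloride | CC(C)[Mg]Cl | starting material
10 | (3S,3aS,4S,8aS)-6,8a-dimethyl-3-(propan-2-yl)-3,3a,4,7,8,8a-hexahydroazulene-3,4-diol (dauca-2,7-diene-4β,6α-diol) | O[C@H]1C=C(C)CC[C@@]2(C)C=C[C@@](O)(C(C)C)[C@H]12 | intermediate
11 | (3S,3aS,4S,6R,8aS)-6,8a-dimethyl-3-(propan-2-yl)-3,3a,4,5,6,7,8,8a-octahydroazulene-3,4,6-triol (dauc-2-ene-4β,6α,8β-triol) | O[C@H]1C[C@](C)(O)CC[C@@]2(C)C=C[C@@](O)(C(C)C)[C@H]12 | intermediate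
12 | vanillic acid (4-hydroxy-3-methoxybenzoic acid) | COc1cc(C(=O)O)ccc1O | starting material
13 | O-(4-hydroxy-3-methoxybenzoyl)-N,N'-diisopropylisourea | COc1cc(C(=O)OC(=NC(C)C)NC(C)C)ccc1O | intermediate
14 | 2-methoxy-4-(oxomethylidene)cyclohexa-2,5-dien-1-one (para-oxoketene) | COC1=CC(=C=O)C=CC1=O | intermediate
15 | (3S,3aS,4S,6R,8aS)-3,6-dihydroxy-6,8a-dimethyl-3-(propan-2-yl)-3,3a,4,5,6,7,8,8a-octahydroazulen-4-yl 4-hydroxy-3-methoxybenzoate (CNP0113302.1) | COc1cc(C(=O)O[C@H]2C[C@](C)(O)CC[C@@]3(C)C=C[C@@](O)(C(C)C)[C@H]23)ccc1O | target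

## Step count and risks

Total step count: 7. Longest linear sequence: 7 steps (1 → 15).

The three steps most likely to fail:

**Step 7 (the new acyl transfer).** The risks are oligomerisation of the oxoketene and low conversion at the hindered C6 hydroxyl. The fallback sets out from 11 and comes back at 15. Steglich acylation with commercial 4-acetoxy-3-methoxybenzoic acid (EDC·HCl, DMAP, CH2Cl2, 23 °C) acylates only the secondary C6 hydroxyl and gives 4β,8β-dihydroxydauc-2-en-6α-yl 4-acetoxy-3-methoxybenzoate F3. K2CO3 in MeOH at 0 °C then removes the phenolic acetate selectively (aryl acetate reacts far faster than the hindered alkyl benzoate) to give 15. This costs one extra step.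

**Step 6 (facial selectivity at C8).** The radical is trapped by O2 under substrate control only, and the ratio may be low or reversed. The fallback sets out from 10 and comes back at 11, replacing radical hydration by catalyst-controlled epoxidation and directed hydride opening. Shi epoxidation of the trisubstituted alkene (fructose-derived ketone catalyst of the enantiomeric series that delivers oxygen to the β face, Oxone (2KHSO5·KHSO4·K2SO4), K2CO3 buffer, MeCN–dimethoxymethane, 0 °C) gives 7β,8β-epoxydauc-2-ene-4β,6α-diol F2. NaAlH2(OCH2CH2OCH3)2 (Red-Al) in THF at 0 °C then opens this trans-2,3-epoxy alcohol at C7 by hydride delivery from the C6 alkoxyaluminate, anti to the epoxide oxygen. The C8–O bond stays intact and 11 is obtained.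

**Step 1 (enantioselectivity on a five-membered enone).** Grignard additions that form quaternary centres give lower ee on cyclopentenones than on cyclohexenones. The fallback sets out from Grignard reagent 3 and comes back at 4, reversing the order in which the two C1 substituents are introduced. Stork–Danheiser addition of 3 to commercial 3-ethoxycyclopent-2-en-1-one, followed by dilute acid, gives 3-(3-methylbut-3-en-1-yl)cyclopent-2-en-1-one F1. Copper-catalysed asymmetric conjugate addition of Me3Al (copper thiophene-2-carboxylate, chiral phosphinamine ligand of the SimplePhos type, Et2O, −30 °C) then installs the methyl group and gives 4. This costs one extra step.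

## Further compounds

F1 | step 1 | 3-(3-methylbut-3-en-1-yl)cyclopent-2-en-1-one | O=C1C=C(CCC(C)=C)CC1
F2 | step 6 | 7β,8β-epoxydauc-2-ene-4β,6α-diol | O[C@H]1[C@@H]2O[C@]2(C)CC[C@@]3(C)C=C[C@@](O)(C(C)C)[C@H]13
F3 | step 7 | 4β,8β-dihydroxydauc-2-en-6α-yl 4-acetoxy-3-methoxybenzoate | COc1cc(C(=O)O[C@H]2C[C@](C)(O)CC[C@@]3(C)C=C[C@@](O)(C(C)C)[C@H]23)ccc1OC(C)=O
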